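Summed over the 3 readings up to 0.500 min, the left-handed substrate of this flask has lost 14.8% of the two hands charged together, and the right-handed substrate 1.00%.

| setting | spring | flask |
|---|---|---|
| left-handed substrate | 0.80 M | 0.80 M |
| right-handed substrate | 0.80 M | 0.80 M |
| coupling partner | 2.4 M | 2.40 M |
| precatalyst | 80 mM | 80 mM |
| remark | the very flask that is asked about, followed so far |  |
| time |  | 5.0 min |

spring run (percent of the left-handed substrate and right-handed substrate together charged)

| time / min | left-handed substrate / % | right-handed substrate / % |
|---|---|---|
| 0.200 | 47.4 | 49.4 |
| 0.333 | 45.5 | 50.2 |
| 0.500 | 42.3 | 49.4 |
| 0.667 | 41.5 | 46.4 |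
| 1.00 | 39.4 | 46.9 |
| 1.50 | 36.0 | 41.4 |
| 2.50 | 30.6 | 37.6 |

(scatter of a reading: 1 percentage point)

- coupling partner is single-handed; left-handed substrate and right-handed substrate are mirror images of each other, charged as a racemate, each of them at the stated concentration
- the numbers in the tables scatter with a standard deviation of 1 percentage point
- reactions considered so far: 2 racemization catalyst -> spent catalyst; coupling partner -> decomposition product; left-handed substrate + racemization catalyst <-> right-handed substrate + racemization catalyst; coupling partner + right-handed substrate -> right-handed product; coupling partner + precatalyst -> racemization catalyst + spent reagent; coupling partner + left-handed substrate -> left-handed product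
- an excess is below zero if the other one leads
- the handed part of coupling partner does not stay in what it makes, so the products of the two hands are mirror images too

1. part of the left-handed substrate and right-handed substrate charged together that has reacted at 5.0 min
2. excess of left-handed product over right-handed product in the product at 5.0 min
3. excess of right-handed substrate over left-handed substrate among what is left of the two at 5.0 min

The ratio of those losses reads s = 14.8, taken as the selectivity factor: the rate constant of coupling partner with left-handed substrate over that with right-handed substrate; it is a rough reading, since the racemization catalyst also moves substrate between the hands and the right-handed loss is a sum of 3 readings that each scatter by 1 percentage point. Coupling partner stands in both product rates and cancels from their ratio, so with ρ, the left-handed over right-handed substrate, held at a mean, integration gives left-handed over right-handed product = sρ, and eP = (sρ − 1)/(sρ + 1).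

Taking the inputs in turn, coupling partner cancels only at a given ρ, so its charge, like that of precatalyst, acts on eP through ρ, read as 0.814 at 2.50 min: this gives eP = 84.7%, and ρ = 1 gives 87.3%. At s = 4.93, eP falls to 60.1%, so this reckoning of eP leans on the reading of s more than on that of ρ. The reckoning here commits to 84.7%.

The forecast, differing from this, stood at 47%, 19% and 17% for c, eP and eS, by “Mass balance gives eP = eS(1−c)/c”.

The flask gives 49.2%, 86.4% and 13.4%.

    2 racemization catalyst → spent catalyst (k = 0.0438 M⁻¹ s⁻¹)
    coupling partner → decomposition product (k = 5.21 × 10⁻⁵ s⁻¹)
    left-handed substrate + racemization catalyst ⇌ right-handed substrate + racemization catalyst, rate k3*[racemization catalyst]*[left-handed substrate] forward; the back reaction follows from the equilibrium constant (k = 0.204 M⁻¹ s⁻¹)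
    coupling partner + right-handed substrate → right-handed product (k = 1.54 × 10⁻⁴ M⁻¹ s⁻¹)
    coupling partner + precatalyst → racemization catalyst + spent reagent (k = 0.0172 M⁻¹ s⁻¹)
    coupling partner + left-handed substrate → left-handed product (k = 0.00253 M⁻¹ s⁻¹)

With ρ taken as the mean of its starting 1 and its end value, 0.763, the same s gives 85.8% on this flask. The neighbouring flask with 0.020 M of precatalyst ends with ρ at 0.569 and eS at 27.5%, so its mean ρ is 0.784 and the reckoning gives eP = 84.1%; that neighbouring flask stands at 84.1%.

The numbers in the tables were generated by integration for substances that don't exist; scatter was added.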